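**Retrosynthetic overview**
1. No ring is built: the central ring is bought as 2,5-dibromohydroquinone (1) and both outer rings as 4-hydroxyphenylboronic acid (2).
2. C–C disconnection: the two aryl–aryl bonds are made first, in one double Suzuki–Miyaura coupling to tetrol 3, which is dehydrogenated to quinone 4.
3. Key disconnection: the quinone C–OAc bond. It is formed last, directly from a ring C–H of 4, through the silylated intermediates 5 and 6, to give the target 7.
4. No protecting group is isolated; the phenols are masked only transiently as Me3Si ethers inside the last step.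

Assumption: the target SMILES contains no stereocentre (the molecule is achiral), so there is no enantiomer to select and no stereocontrol is needed.

**Route**

Step 1
Reactants: 1 2,5-dibromohydroquinone (2,5-dibromobenzene-1,4-diol); 2 4-hydroxyphenylboronic acid (3.0 equiv)
Product: 3 2,5-bis(4-hydroxyphenyl)benzene-1,4-diol
Conditions: Pd(OAc)2 (4 mol%), SPhos (8 mol%), K3PO4 (7 equiv), degassed 1,4-dioxane/H2O 4:1, 90 °C, Ar, 12 h; degassed 1 M HCl work-up
Reagents that add atoms: none
Why: Double Suzuki–Miyaura cross-coupling, in which SPhos-ligated zerovalent palladium inserts even into the electron-rich C–Br bonds of the phenoxide-form dibromohydroquinone, free OH groups are tolerated in aqueous K3PO4, and exclusion of air keeps the product at the hydroquinone level.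

Step 2
Reactants: 3 2,5-bis(4-hydroxyphenyl)benzene-1,4-diol
Product: 4 2,5-bis(4-hydroxyphenyl)-1,4-benzoquinone
Conditions: Ag2O (1.5 equiv), Na2SO4, THF, rt, dark, 1 h; filter through Celite
Reagents that add atoms: none
Why: Hydroquinone-to-quinone dehydrogenation, in which Ag2O removes two electrons and two protons only from the central p-hydroquinone ring, because the isolated outer phenols lie well above its oxidation potential and 4 has no closed-shell over-oxidation product.

Step 3
Reactants: 4 2,5-bis(4-hydroxyphenyl)-1,4-benzoquinone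
Product: 7 neonambiquinone A, via bis-silylated quinone 5 (not isolated), via tetrasilylated acetoxyhydroquinone 6 (not isolated)
Conditions: Me3SiOAc (8 equiv), Me3SiOSO2CF3 (0.3 equiv), MeCN, 0 °C to rt, 6 h; then DDQ (1.1 equiv), H2O (20 equiv), 0 °C, 15 min; pH 5 NaH2PO4/Na2HPO4 buffer work-up
Reagents that add atoms: trimethylsilyl acetate, CC(=O)O[Si](C)(C)C
Why: Proposed new method: a silyl-transfer Thiele–Winter acetoxylation, in which the Me3SiOAc/Me3SiOSO2CF3 pair first caps both phenols as ArOSiMe3 (5), Me3SiOSO2CF3 then O-silylates a quinone carbonyl, the carbonyl oxygen of Me3SiOAc adds to the resulting silyloxy-oxocarbenium ion at the free β-carbon (the two ring C–H are equivalent by symmetry), loss of Me3Si+ to triflate and silylative enolisation give the aromatic bis-silyl ether 6, which cannot add a second acetate and whose ortho oxygen is blocked against acyl migration, and DDQ/H2O finally releases the quinone and the phenols, so that acetate is delivered only as a nucleophile and no phenol ever meets an acyl electrophile; the closest known reaction types are the Thiele–Winter acetoxylation of quinones (Ac2O, strong acid), Lewis-acid-promoted conjugate addition of silyl nucleophiles (Me3SiN3, silyl enol ethers) to quinones, and the oxidative release of quinones from hydroquinone silyl ethers.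

**Compound list**
1 | 2,5-dibromohydroquinone (2,5-dibromobenzene-1,4-diol) | Oc1cc(Br)c(O)cc1Br | starting material
2 | 4-hydroxyphenylboronic acid | OB(O)c1ccc(O)cc1 | starting material
3 | 2,5-bis(4-hydroxyphenyl)benzene-1,4-diol ([1,1':4',1''-terphenyl]-2',4,4'',5'-tetrol) | Oc1ccc(cc1)-c1cc(O)c(cc1O)-c1ccc(O)cc1 | intermediate
4 | 2,5-bis(4-hydroxyphenyl)-1,4-benzoquinone | Oc1ccc(cc1)C1=CC(=O)C(=CC1=O)c1ccc(O)cc1 | intermediate
5 | 2,5-bis[4-(trimethylsilyloxy)phenyl]-1,4-benzoquinone | C[Si](C)(C)Oc1ccc(cc1)C1=CC(=O)C(=CC1=O)c1ccc(O[Si](C)(C)C)cc1 | intermediate (not isolated)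
6 | 2,5-bis(trimethylsilyloxy)-3,6-bis[4-(trimethylsilyloxy)phenyl]phenyl acetate | CC(=O)Oc1c(O[Si](C)(C)C)c(-c2ccc(O[Si](C)(C)C)cc2)cc(O[Si](C)(C)C)c1-c1ccc(O[Si](C)(C)C)cc1 | intermediate (not isolated)
7 | neonambiquinone A, 2,5-bis(4-hydroxyphenyl)-3,6-dioxocyclohexa-1,4-dien-1-yl acetate (2-acetoxy-3,6-bis(4-hydroxyphenyl)-1,4-benzoquinone) | CC(=O)OC1=C(c2ccc(O)cc2)C(=O)C=C(c2ccc(O)cc2)C1=O | target

**Totals and risks**
Total step count: 3. Longest linear sequence: 3 steps (1 → 3 → 4 → 7).

Steps most likely to fail, in order of risk: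

Step 3 (the proposed new acetoxylation). The silyl activation may be too weak for the diaryl quinone, some acetyl may migrate or be lost around the oxidation stage, or traces of Ac2O formed from Me3SiOAc may acetylate a phenol. The fallback uses known chemistry, sets out from 4 and comes back at 7. Thiele–Winter acetoxylation of 4 (Ac2O, cat. HClO4, rt to 40 °C) acetylates both phenols and introduces the third ring oxygen, giving 3,6-bis(4-acetoxyphenyl)benzene-1,2,4-triyl triacetate F1. Methanolysis (HCl, MeOH, reflux, Ar) gives 3,6-bis(4-hydroxyphenyl)benzene-1,2,4-triol F2. Oxidation with Ag2O (THF, rt) gives 2-hydroxy-3,6-bis(4-hydroxyphenyl)-1,4-benzoquinone F3. Acidity-directed mono-acetylation (Et3N 1.0 equiv, then AcCl 1.0 equiv, THF, −40 °C) then gives 7, because only the vinylogous-acid OH (pKa about 4, against about 9–10 for the phenols) is ionised and acylated. The selectivity of this last acylation is the weak point of the fallback.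

Step 1 (Suzuki coupling on the unprotected dibromohydroquinone). Oxidative addition into the dianionic dibromide may be slow, 2 may protodeboronate, or adventitious air may oxidise the hydroquinone. The fallback sets out from 2 and comes back at 3. Compound 2 is coupled with bought 1,4-dibromo-2,5-dimethoxybenzene F4 (Pd(PPh3)4, K2CO3, dioxane/H2O, 90 °C) to give 2',5'-dimethoxy-[1,1':4',1''-terphenyl]-4,4''-diol F5. Both methyl ethers are then cleaved with BBr3 (CH2Cl2, −78 °C to rt) to give 3.

Step 2 (oxidation to the free quinone). Compounds 3 and 4 may co-precipitate as a quinhydrone, the phenolic quinone may stick to the silver residue, or 4 may be too insoluble to handle. The fallback sets out from 3 and comes back at 5, so free 4 is never handled. Compound 3 is persilylated (N,O-bis(trimethylsilyl)acetamide, MeCN, rt) to 2,5-bis(trimethylsilyloxy)-1,4-bis[4-(trimethylsilyloxy)phenyl]benzene F6. Pyridinium chlorochromate, [C5H5NH][CrO3Cl], in CH2Cl2 at rt then releases the quinone from the central bis-silyl ether while the outer aryl silyl ethers stay, giving 5 in solution. Compound 5 is taken straight into the second stage of step 3 (Me3SiOAc 4 equiv, Me3SiOSO2CF3 0.3 equiv).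

**Further compounds**
F1 | step 3 | 3,6-bis(4-acetoxyphenyl)benzene-1,2,4-triyl triacetate | CC(=O)Oc1ccc(cc1)-c1cc(OC(C)=O)c(c(OC(C)=O)c1OC(C)=O)-c1ccc(OC(C)=O)cc1
F2 | step 3 | 3,6-bis(4-hydroxyphenyl)benzene-1,2,4-triol | Oc1ccc(cc1)-c1cc(O)c(c(O)c1O)-c1ccc(O)cc1
F3 | step 3 | 2-hydroxy-3,6-bis(4-hydroxyphenyl)-1,4-benzoquinone | OC1=C(c2ccc(O)cc2)C(=O)C=C(c2ccc(O)cc2)C1=O
F4 | step 1 | 1,4-dibromo-2,5-dimethoxybenzene (bought) | COc1cc(Br)c(OC)cc1Br
F5 | step 1 | 2',5'-dimethoxy-[1,1':4',1''-terphenyl]-4,4''-diol | COc1cc(-c2ccc(O)cc2)c(OC)cc1-c1ccc(O)cc1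
F6 | step 2 | 2,5-bis(trimethylsilyloxy)-1,4-bis[4-(trimethylsilyloxy)phenyl]benzene | C[Si](C)(C)Oc1ccc(cc1)-c1cc(O[Si](C)(C)C)c(cc1O[Si](C)(C)C)-c1ccc(O[Si](C)(C)C)cc1
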